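The six-membered enone is read as a cyclopentanone that has gained one carbon: C2 of the cyclohex-2-enone ring (C1 ketone, C2=C3 alkene, C5 carbinol) is a methylene inserted between the carbonyl carbon C1 and the former α-carbon C3. The precursor is a 1-silyloxybicyclo[3.1.0]hexane that already carries the (S)-carbinol and the whole unprotected side chain. Fe(III) one-electron oxidation cleaves the shared cyclopropane bond, so the five-membered ring becomes the six-membered ketone with chloride at C3, and loss of HCl places the alkene at C2=C3 only. The carbinol configuration is fixed earlier by anti 1,2-addition of a linoleic-acid-derived methyl ketone enolate to (R)-4-silyloxycyclopentenone, whose own stereocentre is then oxidised to the future C1 carbonyl.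

Key step: step 7

Remark on the chemistry: the target carbinol is (S) (CIP order O > ring CH2C(=O) > side-chain CH2C(=O) > ring CH2CH=), and additions to the carbonyl of 4-silyloxycyclopent-2-enones are assumed to occur anti to the silyloxy group.

Step 1
Reactants: 1 linoleic acid, (9Z,12Z)-octadeca-9,12-dienoic acid
Product: 2 (10Z,13Z)-nonadeca-10,13-dien-2-one
Conditions: MeLi (2.3 equiv), Et2O, 0 °C to rt; inverse quench into cold 1 M HCl
Reagents that add atoms: methyllithium, [Li]C
Why: Addition of MeLi to the lithium carboxylate should stop at the dilithium gem-diolate, which releases the methyl ketone only on quench (carboxylic acid to methyl ketone with an organolithium), and the skipped Z,Z-diene is inert to MeLi under these conditions.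

Step 2
Reactants: 2 (10Z,13Z)-nonadeca-10,13-dien-2-one; 3 (R)-4-(tert-butyldimethylsilyloxy)cyclopent-2-en-1-one
Product: 6 (10Z,13Z)-1-[(1R,4R)-4-(tert-butyldimethylsilyloxy)-1-hydroxycyclopent-2-en-1-yl]nonadeca-10,13-dien-2-one (OH cis to OTBS), via lithium enolate 4 (not isolated), via cerium enolate 5 (not isolated)
Conditions: LDA (1.05 equiv), THF, −78 °C; anhydrous CeCl3 (1.2 equiv), −78 °C; then 3 (0.9 equiv), −78 °C; AcOH quench at −78 °C
Reagents that add atoms: none
Why: Kinetic deprotonation at the methyl group and transmetalation to the weakly basic, oxophilic cerium enolate should give clean 1,2-addition to the enone carbonyl (cerium-mediated aldol addition) rather than Michael addition or enolisation with loss of the silyloxy group, and attack anti to the C4 silyloxy group sets the carbinol centre (1R) from the chiral-pool centre (4R).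

Step 3
Reactants: 6 the silyl-protected aldol adduct
Product: 7 (10Z,13Z)-1-[(1R,4R)-1,4-dihydroxycyclopent-2-en-1-yl]nonadeca-10,13-dien-2-one (cis-diol)
Conditions: HF·pyridine, pyridine, THF, 0 °C to rt
Reagents that add atoms: none
Why: Fluoride-driven Si–O cleavage (silyl ether deprotection) under buffered, non-basic conditions should spare the β-hydroxy ketone from retro-aldol cleavage and the tertiary allylic alcohol from ionisation.

Step 4
Reactants: 7 the cis-diol
Product: 8 (4S)-4-hydroxy-4-[(10Z,13Z)-2-oxononadeca-10,13-dien-1-yl]cyclopent-2-en-1-one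
Conditions: activated MnO2 (15 equiv), CH2Cl2, rt
Reagents that add atoms: none
Why: MnO2 oxidises only the secondary allylic alcohol (allylic alcohol oxidation), leaving the tertiary carbinol, the saturated ketone and the isolated Z-alkenes untouched and erasing the stereocentre that has done its work.

Step 5
Reactants: 8 the 4-hydroxycyclopentenone
Product: 9 (10Z,13Z)-1-[(1R)-1-hydroxy-3-(triethylsilyloxy)cyclopent-3-en-1-yl]nonadeca-10,13-dien-2-one
Conditions: Et3SiH (1.2 equiv), RhCl(PPh3)3 (1 mol %), THF, 45 °C
Reagents that add atoms: triethylsilane, CC[SiH](CC)CC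
Why: Rh-catalysed 1,4-hydrosilylation of the enone with a monohydrosilane should deliver the silyl enol ether regiospecifically on the side remote from the carbinol, a regiochemistry that base enolisation could not secure next to the side-chain ketone, while the saturated ketone, the tertiary alcohol and the 1,2-disubstituted alkenes react much more slowly.

Step 6
Reactants: 9 the triethylsilyl enol ether
Product: 11 (10Z,13Z)-1-[(1S,3R,5R)-3-hydroxy-1-(triethylsilyloxy)bicyclo[3.1.0]hexan-3-yl]nonadeca-10,13-dien-2-one (cyclopropane cis to OH), via ethylzinc alkoxide 10 (not isolated)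
Conditions: Et2Zn (2.2 equiv), CH2I2 (1.3 equiv), CH2Cl2, −20 to 0 °C; sat. aq. NH4Cl
Reagents that add atoms: diiodomethane, ICI
Why: In this Simmons–Smith cyclopropanation (Furukawa variant) the zinc alkoxide of the homoallylic tertiary alcohol should deliver the carbenoid to the electron-rich silyl enol ether on its own face faster than methylene is transferred to the remote unactivated Z-alkenes, and the two new ring-fusion centres (cis to OH) are erased in step 7.

Step 7
Reactants: 11 the silyloxycyclopropane
Product: 13 (5S)-5-hydroxy-5-[(10Z,13Z)-2-oxononadeca-10,13-dien-1-yl]cyclohex-2-en-1-one, via β-chloro ketone 12 (not isolated)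
Conditions: FeCl3 (2.3 equiv), pyridine (1.0 equiv), DMF, 0 °C to rt; then NaOAc (6 equiv), MeOH, rt (crude chloride not purified)
Reagents that add atoms: none
Why: Fe(III) takes over the cyclopropanol oxygen from silicon and oxidises it by one electron, the cyclopropoxy radical opens by β-scission of the shared C1–C5 bond to a cyclohexanone radical at C3, this radical abstracts chlorine from a second FeCl3 to give 12, and acetate then removes HCl by E1cB elimination. The closest known reaction is the FeCl3-mediated ring enlargement of 1-silyloxybicyclo[n.1.0]alkanes to cycloalk-2-enones. No ring is closed: the six-membered ring arises from the five-membered one by cleavage of the zero-atom bridge of the bicycle, the former cyclopropane CH2 becoming C2. No lasting stereocentre is created, since both C3 chloride epimers converge on elimination, and the C5 carbinol set in step 2 is touched neither by the radical nor by the base. The step needs cleavage of the internal and not the external cyclopropane bond, which the secondary-versus-primary radical stability and the relief of bicyclic strain secure, and it needs the alkene at C2=C3 only, which follows because C2 is the only carbon that is both α to the ketone and next to C–Cl. Buffering with pyridine and acetate at low temperature is meant to keep the tertiary β-hydroxy ketone from dehydrating towards a phenol, and fast chlorine transfer should keep the radical away from the bis-allylic C–H bonds.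

Compound list
1 | linoleic acid, (9Z,12Z)-octadeca-9,12-dienoic acid | CCCCC/C=C\C/C=C\CCCCCCCC(=O)O | starting material
2 | (10Z,13Z)-nonadeca-10,13-dien-2-one | CCCCC/C=C\C/C=C\CCCCCCCC(C)=O | intermediate
3 | (R)-4-(tert-butyldimethylsilyloxy)cyclopent-2-en-1-one | O=C1C=C[C@H](O[Si](C)(C)C(C)(C)C)C1 | starting material
4 | lithium enolate of 2, lithium (10Z,13Z)-nonadeca-1,10,13-trien-2-olate | [Li]OC(=C)CCCCCCC/C=C\C/C=C\CCCCC | intermediate
5 | cerium enolate of 2, dichlorocerium(III) (10Z,13Z)-nonadeca-1,10,13-trien-2-olate | Cl[Ce](Cl)OC(=C)CCCCCCC/C=C\C/C=C\CCCCC | intermediate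
6 | (10Z,13Z)-1-[(1R,4R)-4-(tert-butyldimethylsilyloxy)-1-hydroxycyclopent-2-en-1-yl]nonadeca-10,13-dien-2-one, OH cis to OTBS | O[C@]1(CC(=O)CCCCCCC/C=C\C/C=C\CCCCC)C=C[C@H](O[Si](C)(C)C(C)(C)C)C1 | intermediate
7 | (10Z,13Z)-1-[(1R,4R)-1,4-dihydroxycyclopent-2-en-1-yl]nonadeca-10,13-dien-2-one, cis-diol | O[C@]1(CC(=O)CCCCCCC/C=C\C/C=C\CCCCC)C=C[C@H](O)C1 | intermediate
8 | (4S)-4-hydroxy-4-[(10Z,13Z)-2-oxononadeca-10,13-dien-1-yl]cyclopent-2-en-1-one | O[C@]1(CC(=O)CCCCCCC/C=C\C/C=C\CCCCC)C=CC(=O)C1 | intermediate
9 | (10Z,13Z)-1-[(1R)-1-hydroxy-3-(triethylsilyloxy)cyclopent-3-en-1-yl]nonadeca-10,13-dien-2-one | O[C@]1(CC(=O)CCCCCCC/C=C\C/C=C\CCCCC)CC=C(O[Si](CC)(CC)CC)C1 | intermediate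
10 | ethylzinc alkoxide of 9 | CC[Zn]O[C@]1(CC(=O)CCCCCCC/C=C\C/C=C\CCCCC)CC=C(O[Si](CC)(CC)CC)C1 | intermediate
11 | (10Z,13Z)-1-[(1S,3R,5R)-3-hydroxy-1-(triethylsilyloxy)bicyclo[3.1.0]hexan-3-yl]nonadeca-10,13-dien-2-one, cyclopropane cis to OH | O[C@]1(CC(=O)CCCCCCC/C=C\C/C=C\CCCCC)C[C@@H]2C[C@]2(O[Si](CC)(CC)CC)C1 | intermediate
12 | (5S)-3-chloro-5-hydroxy-5-[(10Z,13Z)-2-oxononadeca-10,13-dien-1-yl]cyclohexan-1-one, both C3 epimers | O[C@]1(CC(=O)CCCCCCC/C=C\C/C=C\CCCCC)CC(Cl)CC(=O)C1 | intermediate
13 | (5S)-5-hydroxy-5-[(10Z,13Z)-2-oxononadeca-10,13-dien-1-yl]cyclohex-2-en-1-one | CCCCC/C=C\C/C=C\CCCCCCCC(=O)C[C@@]1(O)CC=CC(=O)C1 | target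

Total step count: 7. Longest linear sequence: 7 steps (1 to 13; 6 steps from 3).

Steps most likely to fail

Step 6. The zinc carbenoid may transfer methylene to the 10,13-diene in competition with the directed delivery, and the zinc β-ketol alkoxide may fragment by retro-aldol reaction. The fallback sets out from 3 and cerium enolate 5 and returns at 12; it builds the cyclopropane before the unsaturated chain is present. Pt(0)–divinyltetramethyldisiloxane-catalysed 1,4-hydrosilylation of 3 with iPr3SiH should give (4S)-4-(tert-butyldimethylsilyloxy)-1-(triisopropylsilyloxy)cyclopent-1-ene F1. Et2Zn/CH2I2 then adds methylene anti to the OTBS group to give the bicyclic bis-silyl ether (1S,3S,5R)-3-(tert-butyldimethylsilyloxy)-1-(triisopropylsilyloxy)bicyclo[3.1.0]hexane F2. HF·pyridine removes the secondary TBS ether much faster than the tertiary cyclopropyl TIPS ether and should give (1S,3S,5R)-1-(triisopropylsilyloxy)bicyclo[3.1.0]hexan-3-ol F3. Dess–Martin periodinane (NaHCO3) gives (1S,5S)-1-(triisopropylsilyloxy)bicyclo[3.1.0]hexan-3-one F4. Cerium enolate 5 adds to F4 from the face opposite to the cyclopropane to give the triisopropylsilyl analogue of 11 F5, which has the same configuration as 11. FeCl3 in DMF (gentle warming if the bulky silyl ether is slow) opens F5 to 12, and the route continues as in step 7. The price is that the configuration is relayed through two diastereoselective steps instead of one.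

Step 5. Silane may be consumed by O-silylation of the tertiary alcohol, the rhodium hydride may move the skipped diene into conjugation or reduce the side-chain ketone, and an allyl–rhodium intermediate may lose the neighbouring hydroxyl. The fallback sets out from 6 and returns at 12; instead of removing and re-installing oxygen functionality it moves the double bond of 6. H2-activated [Ir(cod)(PMePh2)2]PF6 in THF at rt should isomerise the allylic silyl ether to the silyl enol ether, since the fully substituted carbinol carbon blocks migration in the other direction, giving (10Z,13Z)-1-[(1R)-3-(tert-butyldimethylsilyloxy)-1-hydroxycyclopent-3-en-1-yl]nonadeca-10,13-dien-2-one F6. Et2Zn/CH2I2 converts it through the ethylzinc alkoxide of F6 F7 into the tert-butyldimethylsilyl analogue of 11 F8, and FeCl3 opens F8 to 12. This path bypasses steps 3 to 5, but migration of the 10,13-diene at the iridium hydride is a real risk and has to be excluded by low catalyst loading and short contact time, which is why it is not the main route.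

Step 2. Proton transfer from the enone to the enolate with loss of silanolate, conjugate addition, reversal of the aldol addition on warming, or incomplete facial selectivity may intervene. The fallback sets out from 2 (with 3) and returns at 6; it replaces the enolate by an aza-enolate. Condensation of 2 with H2NNMe2 gives the N,N-dimethylhydrazone of 2 F9. LDA deprotonates its methyl group to the lithiated hydrazone F10, which should add 1,2 to 3 anti to the silyloxy group to give the β-hydroxy hydrazone F11. Buffered aqueous CuCl2 (THF, pH 7) cleaves the hydrazone to 6.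

Further compounds
F1 | step 6 | (4S)-4-(tert-butyldimethylsilyloxy)-1-(triisopropylsilyloxy)cyclopent-1-ene | CC(C)[Si](OC1=CC[C@H](O[Si](C)(C)C(C)(C)C)C1)(C(C)C)C(C)C
F2 | step 6 | (1S,3S,5R)-3-(tert-butyldimethylsilyloxy)-1-(triisopropylsilyloxy)bicyclo[3.1.0]hexane, cyclopropane anti to OTBS | CC(C)[Si](O[C@]12C[C@H]1C[C@H](O[Si](C)(C)C(C)(C)C)C2)(C(C)C)C(C)C
F3 | step 6 | (1S,3S,5R)-1-(triisopropylsilyloxy)bicyclo[3.1.0]hexan-3-ol | CC(C)[Si](O[C@]12C[C@H]1C[C@H](O)C2)(C(C)C)C(C)C
F4 | step 6 | (1S,5S)-1-(triisopropylsilyloxy)bicyclo[3.1.0]hexan-3-one | CC(C)[Si](O[C@]12C[C@H]1CC(=O)C2)(C(C)C)C(C)C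
F5 | step 6 | (10Z,13Z)-1-[(1S,3R,5R)-3-hydroxy-1-(triisopropylsilyloxy)bicyclo[3.1.0]hexan-3-yl]nonadeca-10,13-dien-2-one | CC(C)[Si](O[C@]12C[C@H]1C[C@](O)(CC(=O)CCCCCCC/C=C\C/C=C\CCCCC)C2)(C(C)C)C(C)C
F6 | step 5 | (10Z,13Z)-1-[(1R)-3-(tert-butyldimethylsilyloxy)-1-hydroxycyclopent-3-en-1-yl]nonadeca-10,13-dien-2-one | O[C@]1(CC(=O)CCCCCCC/C=C\C/C=C\CCCCC)CC=C(O[Si](C)(C)C(C)(C)C)C1
F7 | step 5 | ethylzinc alkoxide of F6 | CC[Zn]O[C@]1(CC(=O)CCCCCCC/C=C\C/C=C\CCCCC)CC=C(O[Si](C)(C)C(C)(C)C)C1
F8 | step 5 | (10Z,13Z)-1-[(1S,3R,5R)-1-(tert-butyldimethylsilyloxy)-3-hydroxybicyclo[3.1.0]hexan-3-yl]nonadeca-10,13-dien-2-one | O[C@]1(CC(=O)CCCCCCC/C=C\C/C=C\CCCCC)C[C@@H]2C[C@]2(O[Si](C)(C)C(C)(C)C)C1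
F9 | step 2 | N,N-dimethylhydrazone of (10Z,13Z)-nonadeca-10,13-dien-2-one | CN(C)N=C(C)CCCCCCC/C=C\C/C=C\CCCCC
F10 | step 2 | lithiated hydrazone (aza-enolate) of F9 | [Li]CC(=NN(C)C)CCCCCCC/C=C\C/C=C\CCCCC
F11 | step 2 | N,N-dimethylhydrazone of 6, (1S,4R) | O[C@]1(CC(=NN(C)C)CCCCCCC/C=C\C/C=C\CCCCC)C=C[C@H](O[Si](C)(C)C(C)(C)C)C1
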